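(The runs come from a simulation on assumed constants, and the scatter is random.)

Start with the easy step, the balance. With C the D charged and T the amount of Z with one E counted as one Z, which is what the readings give, [Z] = T + T − C + [D]. On the reckoning below, the hunch that more D means more free Z holds at the low end of this row, but not at the high end.

| flask | D | Q | remark | time |
|---|---|---|---|---|
| grey | 0.065 M | 0.35 M | run made earlier |  |
| ochre | 0.24 M | 0.35 M | run made earlier |  |
| south-east | 0.060 M | 0.350 M |  | 6.0 h |
| west | 0.12 M | 0.350 M |  | 6.0 h |
| east | 0.25 M | 0.350 M |  | 6.0 h |
| south | 0.50 M | 0.350 M |  | 6.0 h |
| north-west | 1.0 M | 0.350 M |  | 6.0 h |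

- grey (time / h: Z / %): 0.417: 32; 1.00: 50; 2.00: 69; 3.00: 76
- ochre (time / h: Z / %): 0.833: 39; 1.50: 48; 2.50: 60; 3.00: 61

(scatter of a reading: 1.5 percentage points)

- percent here means D units held: one E counts as two
- what is said of Z includes E
- the analysis behind the earlier runs scatters by 1.5 percentage points, standard deviation
- steps thought possible: D + Q -> Z + G; D + Z <-> E
- in an amount of Z, one E counts as one Z
- the concentration of Z that is asked is that of its free form alone
- "hardly changes" means that all values lie within two and a half points (for a concentration: within two and a half percent of the largest)
- a step back or a flat step of under half a percent of the largest counts as no turn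

- [Z] (only what is free in solution) at the end for south-east, west, east, south, north-west, in this order
- the shape of the row from first to last (rises all the way / falls, then rises / rises, then falls / falls all the way / hardly changes)

After 3.00 h the ochre reading puts free Z at 0.0528 M or more, whatever [D] is. That is more than the 0.0494 M of T in the grey run, though the margin is thin against a scatter of 1.5 percentage points. So this reckoning takes the row to start by rising, on that thin margin.

The high end needs one quantity, the parking constant K, the ratio [E]/([D][Z]), read here from the grey run. Its first reading, taken as pseudo-first-order loss of D in Q, gives a rate of 0.925 /h. Its last step climbs 0.0700 /h at a mean T of 72.5 %. Dividing that climb by the rate, lowered for the Q used, leaves free D at 8.75 % of the charge. The balance then puts E at 18.8 % of the charge, each E counted once here, and free Z at 53.7 %, so K reads 61.4 /M, a figure that carries the scatter of the readings.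

In north-west the charge of Q is less than that of D, so Q is the limiting reagent: T can reach 0.350 M, and if that Z is taken as parked as E, the balance leaves about 0.300 M of free D. Then [E]/[Z] = K[D] = N = 18.4, whose common logarithm is 1.27. Taking E as T, free Z lies that many powers of ten below 0.350 M, at about 0.0190 M, which is less than the ochre figure. The reckoning therefore says the row rises, then falls.

The forecast gives 0.044 M, 0.071 M, 0.1 M, 0.1 M and 0.041 M, shape rises, then falls, on the ground that “leftover D ties Z up as E”, and it parts from this reckoning at north-west, 0.041 M against 0.0190 M.

The flasks give 0.0498 M, 0.0806 M, 0.113 M, 0.104 M and 0.0201 M, shape rises, then falls. At 6.00 h north-west holds 0.103 % of its Q and 32.1 % of its D.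

    D + Q → Z + G (k = 0.0500 /M/min)
    D + Z ⇌ E, settled at all times (K = 51.0 /M)

In south, K as read, times the 0.0342 M of D at the end, makes N 2.10. A T of 0.285 M divided by one plus N gives 0.0920 M, where the south flask stands at 0.104 M.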